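# Robustol by stapling a dibromo diaryl ether with a C14 bis-borane

Atom labels:
- **Ring A:** A1 (chain), A3 (OH), A5 (ether O).
- **Ring B:** B1 (ether O), B2 and B6 (OH), B4 (chain).
- **Chain:** C1 (on B4) to C14 (on A1).

## The problem

Robustol (11) is a 22-membered cyclophane whose two benzene rings are joined twice. One link is the ether oxygen (A5–O–B1). The other is an unbranched (CH2)14 chain from B4 to A1. Ring A is 1,3,5-substituted and bridged meta, whereas ring B holds the ether oxygen between two hydroxyls and is bridged para. There is no stereocentre, and the ring is wide enough that no stable planar-chiral form is expected, so the task is one of connectivity and entropy only. The chain has no heteroatom, branch or unsaturation, so it gives no conformational help in ring closure, and any handle used to build it would have to be erased afterwards. The B1–O bond sits between two oxygen substituents and is the most hindered bond of the molecule, which argues for making it early and intermolecularly. The three phenols, above all the electron-rich 2-aryloxyresorcinol of ring B, are acidic and easily oxidised. They do not tolerate boranes, copper salts or basic palladium catalysis, so they stay masked until the end. The enabling feature is that both chain termini are aryl–CH2 bonds (A1–C14 and B4–C1). A1 and B4 are also the only C–H positions of the parent diaryl ether 3 without an ortho substituent, so one sterically governed operation activates both, and one symmetrical C14 unit joins both.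

## Retrosynthesis

**Unmasking (11 ⇒ 10).**
- **Cut:** the three phenolic O–H groups are traced back to O–CH3 bonds in robustol trimethyl ether 10.
- **Against the neighbours:** benzyl ethers would offer the borylation catalyst further unhindered C–H bonds. Silyl ethers would not outlast hot aqueous copper halide or aqueous carbonate. Bulky groups would distort the steric map on which the borylation relies.
- **Simplification:** the skeleton is unchanged, but every earlier intermediate is free of acidic and oxidisable groups.
- **Forward demand:** three alkyl–oxygen bonds must break while the aryl–O–aryl bridge stays intact.

**The staple (10 ⇒ 6 + 9).**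
- **Cut:** A1–C14 and B4–C1 are cut together.
- **Against the neighbours:** opening the ring at A5–O or B1–O would make the most hindered bond the ring-closing one, and it would need a linear precursor with two differentiated chain ends. A cut inside the chain would need two chain pieces and leave a C=C bond to reduce.
- **Simplification:** only the double aryl–CH2 cut turns the chain into one symmetrical reagent, bis-borane 9, and the aromatic half into the small acyclic dibromide 6. The macrocycle and all chain carbons disappear from the aromatic precursor in one move.
- **Forward demand:** the twofold B-alkyl Suzuki–Miyaura coupling must close the ring faster than it builds oligomers, and it must avoid β-hydride elimination.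

**The borane (9 ⇒ 7 + 8).**
- **Cut:** the two terminal C–B bonds are cut, giving tetradeca-1,13-diene 7 and 9-BBN 8.
- **Against the neighbours:** 8 places boron cleanly on the terminal carbon, and its bicyclic B–C bonds stay behind in transmetalation, so only the primary chain end transfers.
- **Simplification:** the precursor is a commercial hydrocarbon that already holds all fourteen carbons.
- **Forward demand:** complete double hydroboration with no free alkene left.

**Halogen for boron (6 ⇒ 5).**
- **Cut:** both C–Br bonds are traced back to C–B bonds in bis-boronate 5.
- **Against the neighbours:** direct electrophilic bromination of 3 is ruled out. Its oxygen substituents direct to A2, A4, A6 and B3/B5, never to A1, which is meta to both donors.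
- **Simplification:** none in size, but the problem becomes one of steric rather than electronic selectivity.
- **Forward demand:** strictly ipso replacement with no further ring bromination.

**Two C–H bonds (5 ⇒ 3 + 4).**
- **Cut:** the A1–B and B4–B bonds are cut to C–H bonds of diaryl ether 3, with bis(pinacolato)diboron 4 as boron source.
- **Against the neighbours:** building each ring with its halogen in place would need two more elaborate building blocks and a coupling that tolerates C–Br bonds.
- **Simplification:** 3 carries no handle at all.
- **Forward demand:** both rings must react, each at its single open position.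

**The ether bond (3 ⇒ 1 + 2).**
- **Cut:** A5–O is cut, giving 2,6-dimethoxyphenol 1 and 3-bromoanisole 2.
- **Against the neighbours:** cutting B1–O instead would require substitution at a carbon flanked by two methoxy groups on an electron-rich ring.
- **Simplification:** with the chosen polarity the steric load lies only on the nucleophile, and both partners are commodity chemicals.
- **Forward demand:** the Ullmann coupling has to accept a 2,6-disubstituted phenoxide.

## Roads not taken

Alternative 1:
- **Cut:** the ring B oxygens are cut, with B2–O and B6–O traced back to formyl groups. The resulting macrocyclic dialdehyde A2 is opened at B1–O to the open-chain fluoro dialdehyde phenol A1.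
- **Forward key step:** A1 closes by intramolecular SNAr to A2. The key step then oxidises A2 twice with mCPBA (Baeyer–Villiger aryl migration) and cleaves the formates to robustol ring A methyl ether A3. One demethylation remains.
- **Merits:** two ortho formyl groups make the fluoride very reactive, so the hindered ether bond forms under mild base without metal. The ring closure is unimolecular, and two of the three phenols emerge free.
- **Weak points:** A1 joins two different arenes through a C14 chain, which needs two separate C–C couplings on a differentiated chain, with aldehydes protected on the way. Two carbons are installed only to be excised. In the first oxidation the migrating ring still bears a second formyl group, so hydride migration to the carboxylic acid competes. The emerging resorcinol also meets peracid.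
- **Comparison:** in reliability of the ring-closing event this road is better than the chosen one. Against that stand five steps from commodity materials, a chain that needs no end differentiation, and no redox detour.

Alternative 2:
- **Cut:** ring A itself is cut at A3–A4, A5–A6 and A2–A3, which leads to the tethered cyclobutenone–aryl ethynyl ether A4.
- **Forward key step:** heating A4 opens the cyclobutenone to a vinylketene, which adds to the ynol ether. Four-electron opening, six-electron closure and tautomerisation then give robustol ring B dimethyl ether A5, so ring A and the macrocycle form together.
- **Merits:** the 1,3,5-pattern follows from the mechanism, the A3 phenol is born free, no metal is needed, and two rings form in one step against one in the chosen plan.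
- **Weak points:** the first bond-forming event pairs a transient ketene with an alkyne some twenty atoms away. At the dilution a macrocycle demands, ketene dimerisation and acylation of the product phenol by unreacted ketene become competitive. This benzannulation has not been shown as a large-ring closure. A4 carries two sensitive termini on one chain, each needing several steps, and the ethynyl ether must be made from a hindered phenol.
- **Comparison:** this road is the more inventive, but its key step is unproven. The chosen plan rests on a reaction type known for this bond and for cyclophane formation, and it is much shorter.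

Alternative 3:
- **Cut:** A5–O is cut with ring A held at the cyclohexenone level, which leads to the open-chain chloroenone phenol A6.
- **Forward key step:** the ring B phenoxide of A6 adds to the 3-chloroenone and expels chloride, giving the racemic macrocyclic 3-aryloxycyclohexenone A7. Aromatisation gives A5, and demethylation gives 11.
- **Merits:** a vinylogous acid chloride is an unhindered, very reactive acceptor, well suited to the crowded phenoxide. The closure is unimolecular and metal-free.
- **Weak points:** the carbocycle of A6 with its long chain has to be built in several steps of its own. A7 is a vinylogous ester that can exchange its aryloxy group. Dehydrogenation must be carried out next to the electron-rich ring B. A stereocentre is made only to be destroyed.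
- **Comparison:** as in alternative 1, closing one bond is safer than forming two in one pot. The chosen plan answers with aromatic rings bought ready-made, no oxidation-level adjustment, and about half the steps or fewer.

Key step: step 4

Remark: 9-BBN (8) is drawn as the monomer, and equivalents are counted per B–H bond.

## Route

Step 1
Reactants: 1 2,6-dimethoxyphenol; 2 3-bromoanisole
Product: 3 1,3-dimethoxy-2-(3-methoxyphenoxy)benzene
Conditions: CuI (10 mol %), picolinic acid (20 mol %), K3PO4 (2 equiv), DMSO, 100 °C, Ar
Reagents that add atoms: none
Why: Ligand-accelerated Ullmann diaryl ether synthesis, in which picolinic acid keeps the copper phenoxide reactive enough for 2,6-disubstituted phenols to couple with aryl bromides at moderate temperature. The new bond forms at the unhindered carbon A5 of 2, so only the nucleophile is crowded, and exclusion of air prevents oxidative para-coupling of 1.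

Step 2
Reactants: 3 1,3-dimethoxy-2-(3-methoxyphenoxy)benzene; 4 bis(pinacolato)diboron
Product: 5 bis-boronate of 3 with Bpin at A1 and B4, 2-{3-methoxy-5-[2,6-dimethoxy-4-(4,4,5,5-tetramethyl-1,3,2-dioxaborolan-2-yl)phenoxy]phenyl}-4,4,5,5-tetramethyl-1,3,2-dioxaborolane
Conditions: [Ir(OMe)(cod)]2 (3 mol %), dtbpy (6 mol %), 4 (2.5 equiv), THF, 80 °C, sealed tube
Reagents that add atoms: bis(pinacolato)diboron 4 (listed as reactant), CC1(C)OB(OC1(C)C)B1OC(C)(C)C(C)(C)O1
Why: Sterically governed iridium-catalysed aromatic C–H borylation, in which the crowded tris(boryl)iridium species avoids C–H bonds next to substituents. Ring A, a 1,3-disubstituted arene, should react only at A1, and ring B, a 1,2,3-trisubstituted arene, only at B4. Ethers are inert, and a third borylation would have to occur ortho to oxygen.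

Step 3
Reactants: 5 bis-boronate
Product: 6 1-bromo-3-(4-bromo-2,6-dimethoxyphenoxy)-5-methoxybenzene
Conditions: CuBr2 (6.5 equiv), MeOH/H2O 1:1, 80 °C, sealed tube
Reagents that add atoms: CuBr2, [Cu+2].[Br-].[Br-]
Why: Copper-mediated ipso-bromodeboronation of aryl pinacol boronates, which runs by boron-to-copper transmetalation, oxidation by a second CuBr2 to trivalent arylcopper, and C–Br reductive elimination at the same carbon. The meta pattern set in step 2 is thereby carried over unchanged. The borylation–CuBr2 pair is the established route to bromides that electrophilic bromination cannot give.

Step 4
Reactants: 6 1-bromo-3-(4-bromo-2,6-dimethoxyphenoxy)-5-methoxybenzene; 7 tetradeca-1,13-diene; 8 9-borabicyclo[3.3.1]nonane (9-BBN)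
Product: 10 robustol trimethyl ether (22-membered macrocycle), via bis(9-BBN) adduct 9 (not isolated)
Conditions: 7, 8 (0.5 M in THF, 2.05 equiv), THF, 0 °C to rt; 6 (1.0 equiv) dissolved in this solution, then syringe pump (20 h) into Pd(dppf)Cl2·CH2Cl2 (20 mol %), AsPh3 (20 mol %), Cs2CO3 (6 equiv), degassed THF/DMF/H2O, 60 °C, final ca. 1 mM
Reagents that add atoms: none
Why: 9-BBN adds to both terminal alkenes of 7 with boron on the end carbons (anti-Markovnikov hydroboration), so 9 delivers all fourteen carbons as a linear 1,14-dinucleophile. The coupling is a twofold B-alkyl Suzuki–Miyaura reaction: zerovalent palladium inserts into a C–Br bond of 6, the borate formed from 9 and base passes its primary alkyl group to divalent palladium, and reductive elimination forms the aryl–CH2 bond. The closest known reaction types are B-alkyl Suzuki macrocyclisation of ω-boryl halides and the stapling of dihaloarenes with bis-hydroborated α,ω-dienes to cyclophanes, so only the molecule is new. The first cycle is intermolecular and gives an open-chain bromoaryl alkylborane; in the second, oxidative addition at the remaining C–Br bond is followed by intramolecular transmetalation to a 23-membered palladacycle, which contracts on reductive elimination to the strain-free 22-membered ring. Either order (A1 first or B4 first) leads to 10, so no selectivity between the two bromides is required. The selectivity that matters is ring closure against chain growth: 6 and 9, inert to each other without catalyst, are fed from one syringe in strictly equimolar amount into a hot, catalyst-rich solution, so the stationary concentration of free ends stays below the effective molarity of the tethered borane. The wide bite angle of dppf speeds reductive elimination past β-hydride elimination, and AsPh3 with Cs2CO3 in wet THF/DMF accelerates transmetalation. No stereocentre is formed, and the methyl ethers and the diaryl ether are inert to borane, base and palladium.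

Step 5
Reactants: 10 robustol trimethyl ether
Product: 11 robustol
Conditions: BBr3 (9 equiv), CH2Cl2, −78 °C to rt; then ice-water, Ar
Reagents that add atoms: none
Why: Lewis-acid-mediated aryl methyl ether cleavage, in which BBr3 binds each methoxy oxygen and bromide attacks the methyl carbon by SN2. No such attack is possible at the two sp2 carbons of the diaryl ether, so only the three O–CH3 bonds break. Hydrolysis of the aryl borates on work-up frees the phenols, and work-up under argon limits their oxidation.

## Compound list

1 | 2,6-dimethoxyphenol | COc1cccc(OC)c1O | starting material
2 | 3-bromoanisole | COc1cccc(Br)c1 | starting material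
3 | 1,3-dimethoxy-2-(3-methoxyphenoxy)benzene | COc1cccc(Oc2c(OC)cccc2OC)c1 | intermediate
4 | bis(pinacolato)diboron | CC1(C)OB(OC1(C)C)B1OC(C)(C)C(C)(C)O1 | starting material
5 | 2-{3-methoxy-5-[2,6-dimethoxy-4-(4,4,5,5-tetramethyl-1,3,2-dioxaborolan-2-yl)phenoxy]phenyl}-4,4,5,5-tetramethyl-1,3,2-dioxaborolane | COc1cc(B2OC(C)(C)C(C)(C)O2)cc(Oc2c(OC)cc(B3OC(C)(C)C(C)(C)O3)cc2OC)c1 | intermediate
6 | 1-bromo-3-(4-bromo-2,6-dimethoxyphenoxy)-5-methoxybenzene | COc1cc(Br)cc(c1)Oc1c(OC)cc(Br)cc1OC | intermediate
7 | tetradeca-1,13-diene | C=CCCCCCCCCCCCC=C | starting material
8 | 9-borabicyclo[3.3.1]nonane (9-BBN, drawn as monomer) | B1C2CCCC1CCC2 | starting material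
9 | 1,14-bis(9-borabicyclo[3.3.1]nonan-9-yl)tetradecane | B1(C2CCCC1CCC2)CCCCCCCCCCCCCCB1C2CCCC1CCC2 | intermediate
10 | robustol trimethyl ether (OMe at A3, B2, B6; (CH2)14 from B4 to A1; A5–O–B1) | COc1cc2cc(c1)Oc1c(OC)cc(cc1OC)CCCCCCCCCCCCCC2 | intermediate
11 | robustol | Oc1cc2cc(c1)Oc1c(O)cc(cc1O)CCCCCCCCCCCCCC2 | target

## Step count and risks

Total step count: 5, with hydroboration and coupling run as one operation. Longest linear sequence: 5 (1 → 3 → 5 → 6 → 10 → 11).

**Step 4 (key step).** The likeliest failure is chain growth outrunning ring closure. The first bond needs a bimolecular encounter while the second needs dilution, so free ends may meet other molecules and give linear or cyclic oligomers. Any drift from equimolar feed leaves ends with no partner. Hydrodebromination, protodeboronation or β-hydride elimination at the open-chain stage also ends the sequence before closure. The fallback sets out from 6 and returns at 10, and it separates chain attachment from ring closure. Twofold Negishi coupling of 6 uses oct-7-en-1-ylzinc bromide F1, made by zinc insertion into commercial 8-bromooct-1-ene, with Pd(dppf)Cl2 in THF/DMA. It should give 1-methoxy-3-(oct-7-en-1-yl)-5-[2,6-dimethoxy-4-(oct-7-en-1-yl)phenoxy]benzene F2, and here an excess of the nucleophile is harmless. Ring-closing metathesis with the second-generation Grubbs catalyst in dilute CH2Cl2 then closes the 22-membered cycloalkene F3, whose alkene geometry is irrelevant. Hydrogenation (H2, Pd/C, EtOAc) gives 10.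

**Step 3.** Hot CuBr2 with the acid it releases may brominate the activated positions of ring A, a resorcinol diether. Protodeboronation in aqueous methanol may also remove a boryl group before copper does. The fallback sets out from 5 and returns at 10, and it avoids halogenating agents altogether. Oxidation of 5 (NaBO3·4H2O, THF/H2O) should give 3-(4-hydroxy-2,6-dimethoxyphenoxy)-5-methoxyphenol F4. Tf2O and pyridine in CH2Cl2 convert it into the bis(triflate) F5. F5 is then stapled with 9 under the slow-addition regime of step 4 (Pd(dppf)Cl2, K3PO4, THF/dioxane), since aryl triflates are established partners of alkyl-9-BBN reagents.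

**Step 2.** Both rings are electron rich and therefore slow in C–H activation, so the second borylation may stall as the catalyst decays. Some leakage to positions ortho to methoxy may occur on forcing. The fallback sets out from 1 and returns at 6, and it places the halogens before the ether bond is made. Para-bromination of 1 with NBS in CHCl3 gives 4-bromo-2,6-dimethoxyphenol F6. Chan–Lam coupling of F6 with commercial (3-bromo-5-methoxyphenyl)boronic acid (Cu(OAc)2, pyridine, 4 Å molecular sieves, CH2Cl2, air, rt) gives 6. Both C–Br bonds are inert to divalent copper at room temperature.

**Step 1.** The crowded phenoxide may couple slowly. Prolonged heating then favours hydrodebromination of 2 and, with traces of air, copper-mediated oxidative coupling of 1 at its free para position. The fallback sets out from 1 and returns at 3, and it uses metal-free arylation at trivalent iodine. (3-Methoxyphenyl)(2,4,6-trimethoxyphenyl)iodonium tosylate F7 is made in one pot from commercial 3-iodoanisole, mCPBA, TsOH and 1,3,5-trimethoxybenzene. It arylates the potassium salt of 1 (KOt-Bu, toluene, warm) by ligand coupling, which is little affected by ortho substituents on the phenoxide. The electron-rich trimethoxyphenyl group stays on iodine.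

## Further compounds

F1 | step 4 | oct-7-en-1-ylzinc bromide | C=CCCCCCC[Zn]Br
F2 | step 4 | 1-methoxy-3-(oct-7-en-1-yl)-5-[2,6-dimethoxy-4-(oct-7-en-1-yl)phenoxy]benzene | COc1cc(CCCCCCC=C)cc(Oc2c(OC)cc(CCCCCCC=C)cc2OC)c1
F3 | step 4 | 22-membered cycloalkene (robustol trimethyl ether with a C7=C8 double bond in the chain, E/Z mixture) | COc1cc2cc(c1)Oc1c(OC)cc(cc1OC)CCCCCCC=CCCCCCC2
F4 | step 3 | 3-(4-hydroxy-2,6-dimethoxyphenoxy)-5-methoxyphenol | COc1cc(O)cc(Oc2c(OC)cc(O)cc2OC)c1
F5 | step 3 | bis(triflate) of F4 | COc1cc(OS(=O)(=O)C(F)(F)F)cc(Oc2c(OC)cc(OS(=O)(=O)C(F)(F)F)cc2OC)c1
F6 | step 2 | 4-bromo-2,6-dimethoxyphenol | COc1cc(Br)cc(OC)c1O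
F7 | step 1 | (3-methoxyphenyl)(2,4,6-trimethoxyphenyl)iodonium 4-methylbenzenesulfonate | COc1cccc(c1)[I+]c1c(OC)cc(OC)cc1OC.Cc1ccc(cc1)S(=O)(=O)[O-]
A1 | alternative 1 | 2-fluoro-5-[14-(3-hydroxy-5-methoxyphenyl)tetradecyl]benzene-1,3-dicarbaldehyde | COc1cc(O)cc(CCCCCCCCCCCCCCc2cc(C=O)c(F)c(C=O)c2)c1
A2 | alternative 1 | macrocyclic dialdehyde (robustol skeleton, CHO at B2 and B6, OMe at A3) | COc1cc2cc(c1)Oc1c(C=O)cc(cc1C=O)CCCCCCCCCCCCCC2
A3 | alternative 1 | robustol ring A methyl ether | COc1cc2cc(c1)Oc1c(O)cc(cc1O)CCCCCCCCCCCCCC2
A4 | alternative 2 | 3-[14-(4-ethynyloxy-3,5-dimethoxyphenyl)tetradecyl]cyclobut-2-en-1-one | O=C1CC(CCCCCCCCCCCCCCc2cc(OC)c(OC#C)c(OC)c2)=C1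
A5 | alternative 2 | robustol ring B dimethyl ether | COc1cc2cc(OC)c1Oc1cc(O)cc(c1)CCCCCCCCCCCCCC2
A6 | alternative 3 | racemic 3-chloro-5-[14-(4-hydroxy-3,5-dimethoxyphenyl)tetradecyl]cyclohex-2-en-1-one | COc1cc(CCCCCCCCCCCCCCC2CC(Cl)=CC(=O)C2)cc(OC)c1O
A7 | alternative 3 | racemic macrocyclic 3-aryloxycyclohex-2-enone | COc1cc2cc(OC)c1OC1=CC(=O)CC(C1)CCCCCCCCCCCCCC2
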